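**Plan**

- Retrosynthesis: after removal of the benzyl groups and of the 6‑O‑methyl/7‑O‑benzyl pair, ring A is cut at C8–C8a (electrocyclic bond) and at C4a–C5 (carbonyl addition). C5, C6, C7 and C8, four contiguous oxygen‑bearing carbons, are the four carbons of a squarate, and C4a=C8a is the C5=C6 alkene of a 2‑aryl‑3‑methoxy‑4‑pyranone.
- The pyranone (ring C) is cut at O1–C6 and C5–C6 (one‑carbon unit, enaminone cyclisation), at C3–C4 (C‑acetylation) and at C1'–C2 (Friedel–Crafts acylation of the ring B arene).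
- Forward order: ring B arene, aryl methoxymethyl ketone, 1,3‑diketone, ring C as the 5‑iodopyranone, squarate adduct, ring A by thermal ring expansion, then O‑alkylation and deprotection.
- The squarate is the symmetric di‑tert‑butyl ester, so the carbonyl addition cannot give regioisomers. O6 and O7 are told apart later through the higher acidity of the 7‑hydroxyl. A mixed methyl/tert‑butyl ester would save two steps, but its site of attack cannot be predicted with confidence.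
- Stereochemistry: the target is achiral. The stereocentres of 7, 12 and 14 are racemic and are erased by enolisation or aromatisation.

Key step: step 7

Remark: 3,4‑bis(benzyloxy)benzaldehyde, methoxyacetic acid and 3,4‑di‑tert‑butoxycyclobut‑3‑ene‑1,2‑dione are taken as purchasable.

**Route**

Step 1
Reactants: 1 3,4‑bis(benzyloxy)benzaldehyde
Product: 3 3,4‑bis(benzyloxy)phenol, via aryl formate 2 (not isolated)
Conditions: mCPBA, CH2Cl2, 0 °C → rt; aq. NaHCO3 wash; then cat. K2CO3, MeOH, rt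
Reagents that add atoms: mCPBA, OOC(=O)c1cccc(Cl)c1
Why: Baeyer–Villiger (Dakin‑type) oxidation, in which the electron‑rich aryl group migrates in preference to hydride and the resulting aryl formate is transesterified by methanol under mild base without touching the benzyl ethers.

Step 2
Reactants: 3 3,4‑bis(benzyloxy)phenol
Product: 4 1,2‑bis(benzyloxy)‑4‑methoxybenzene
Conditions: MeI, K2CO3, acetone, 50 °C
Reagents that add atoms: iodomethane, CI
Why: Williamson ether synthesis on the only free hydroxyl.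

Step 3
Reactants: 4 1,2‑bis(benzyloxy)‑4‑methoxybenzene; 5 methoxyacetic acid
Product: 6 1‑[4,5‑bis(benzyloxy)‑2‑methoxyphenyl]‑2‑methoxyethan‑1‑one
Conditions: (CF3CO)2O, cat. H3PO4, CH2Cl2, 0 °C → rt
Reagents that add atoms: none
Why: Friedel–Crafts acylation through the mixed trifluoroacetic anhydride, directed to C5 of 4 because it is the only unhindered position activated by an ortho‑methoxy and a para‑benzyloxy group (the site at which 1,2,4‑trialkoxybenzenes are acylated), under conditions free of any Lewis acid able to cleave benzyl ethers.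

Step 4
Reactants: 6 1‑[4,5‑bis(benzyloxy)‑2‑methoxyphenyl]‑2‑methoxyethan‑1‑one
Product: 7 1‑[4,5‑bis(benzyloxy)‑2‑methoxyphenyl]‑2‑methoxybutane‑1,3‑dione (racemic, enolisable)
Conditions: LiN(SiMe3)2 (2.1 equiv), THF–toluene, −78 °C; AcCl, −78 → 0 °C; aq. HCl
Reagents that add atoms: acetyl chloride, CC(Cl)=O
Why: Crossed Claisen‑type C‑acylation of a lithium enolate, regiochemically unambiguous because 6 has a single enolisable position, with the second equivalent of base holding the more acidic diketone as its enolate so that it is not acylated again.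

Step 5
Reactants: 7 1‑[4,5‑bis(benzyloxy)‑2‑methoxyphenyl]‑2‑methoxybutane‑1,3‑dione
Product: 9 2‑[4,5‑bis(benzyloxy)‑2‑methoxyphenyl]‑5‑iodo‑3‑methoxy‑4H‑pyran‑4‑one, via enaminone 8 (not isolated)
Conditions: Me2NCH(OMe)2, toluene, 80 °C; evaporate; then I2, NaHCO3, CH2Cl2, rt
Reagents that add atoms: N,N‑dimethylformamide dimethyl acetal, COC(OC)N(C)C; iodine, II
Why: Aminomethylenation of the only methyl group followed by iodocyclisation of the enaminone (the reaction type that turns 2‑hydroxyaryl enaminones into 3‑iodochromones), in which iodine attacks the enaminone α‑carbon, the enol oxygen of the aryl ketone closes onto the iminium carbon and dimethylamine is lost, while molecular iodine without an oxidant leaves the alkoxyarene untouched.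

Step 6
Reactants: 9 2‑[4,5‑bis(benzyloxy)‑2‑methoxyphenyl]‑5‑iodo‑3‑methoxy‑4H‑pyran‑4‑one; 10 3,4‑di‑tert‑butoxycyclobut‑3‑ene‑1,2‑dione
Product: 12 4‑{6‑[4,5‑bis(benzyloxy)‑2‑methoxyphenyl]‑5‑methoxy‑4‑oxo‑4H‑pyran‑3‑yl}‑2,3‑di‑tert‑butoxy‑4‑hydroxycyclobut‑2‑en‑1‑one (racemic), via pyranonylmagnesium chloride 11 (not isolated)
Conditions: iPrMgCl·LiCl, THF, −78 → −60 °C; then 10, −78 → −40 °C; aq. NH4Cl
Reagents that add atoms: none
Why: Iodine–magnesium exchange at an sp2 C–I bond next to a carbonyl is fast at low temperature and gives a C–Mg species far less prone than a lithium analogue to eliminate the ring oxygen, and its 1,2‑addition to either of the two equivalent carbonyl groups of the symmetric squarate can give only one constitution (the new carbinol centre is racemic and is destroyed in step 7).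

Step 7
Reactants: 12 4‑{6‑[4,5‑bis(benzyloxy)‑2‑methoxyphenyl]‑5‑methoxy‑4‑oxo‑4H‑pyran‑3‑yl}‑2,3‑di‑tert‑butoxy‑4‑hydroxycyclobut‑2‑en‑1‑one
Product: 15 2‑[4,5‑bis(benzyloxy)‑2‑methoxyphenyl]‑6,7‑di‑tert‑butoxy‑5,8‑dihydroxy‑3‑methoxy‑4H‑chromen‑4‑one, via dienylketene 13 (not isolated), via dienone 14 (not isolated)
Conditions: degassed toluene, 110 °C, argon; crude product used at once
Reagents that add atoms: none
Why: Heating opens the cyclobutenone by conrotatory 4π‑electrocyclic cleavage of the C1–C4 bond to the dienylketene 13, whose ketene carbon closes by disrotatory 6π‑electrocyclisation onto the pyranone CH carbon next to the ring oxygen (the C8–C8a bond), and enolisation of the dienone 14 aromatises ring A to the 5,8‑hydroquinone. The closest known reaction type is the Moore rearrangement of 4‑aryl‑ and 4‑alkenyl‑4‑hydroxycyclobutenones derived from squarates to fused hydroquinones. Ring A closes as a six‑membered carbocycle by a thermally allowed 6π‑electrocyclisation of the ketene–alkene–alkene triad, and ring C stays intact. No stereocentre survives: the carbinol centre of 12 becomes sp2 in 13 and the C8a centre of 14 is removed by tautomerisation. The step needs outward rotation of the hydroxyl during ring opening, which this donor group secures and which turns the pyranonyl group toward the ketene; carbon–carbon closure is then possible only at the single CH next to the attachment carbon, the other neighbour being the C4 carbonyl carbon. Because both squarate oxygens carry the same tert‑butyl group, no regiochemical question arises in ring A, and C5–C8 arrive with all four oxygens in place.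

Step 8
Reactants: 15 2‑[4,5‑bis(benzyloxy)‑2‑methoxyphenyl]‑6,7‑di‑tert‑butoxy‑5,8‑dihydroxy‑3‑methoxy‑4H‑chromen‑4‑one
Product: 16 2‑[4,5‑bis(benzyloxy)‑2‑methoxyphenyl]‑6,7‑di‑tert‑butoxy‑5‑hydroxy‑3,8‑dimethoxy‑4H‑chromen‑4‑one
Conditions: MeI (1.3 equiv), K2CO3, degassed acetone, rt, argon
Reagents that add atoms: iodomethane, CI
Why: Williamson methylation that discriminates by hydrogen bonding, since the 5‑hydroxyl is chelated to the C4 carbonyl and stays free while the unchelated 8‑hydroxyl is alkylated, which also removes the air‑sensitive hydroquinone.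

Step 9
Reactants: 16 2‑[4,5‑bis(benzyloxy)‑2‑methoxyphenyl]‑6,7‑di‑tert‑butoxy‑5‑hydroxy‑3,8‑dimethoxy‑4H‑chromen‑4‑one
Product: 17 2‑[4,5‑bis(benzyloxy)‑2‑methoxyphenyl]‑5,6,7‑trihydroxy‑3,8‑dimethoxy‑4H‑chromen‑4‑one
Conditions: CF3CO2H, CH2Cl2, 0 °C → rt, argon
Reagents that add atoms: none
Why: Acidolysis of aryl tert‑butyl ethers with loss of 2‑methylpropene is much faster than cleavage of benzyl or methyl aryl ethers.

Step 10
Reactants: 17 2‑[4,5‑bis(benzyloxy)‑2‑methoxyphenyl]‑5,6,7‑trihydroxy‑3,8‑dimethoxy‑4H‑chromen‑4‑one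
Product: 18 7‑(benzyloxy)‑2‑[4,5‑bis(benzyloxy)‑2‑methoxyphenyl]‑5,6‑dihydroxy‑3,8‑dimethoxy‑4H‑chromen‑4‑one
Conditions: BnBr (1.05 equiv), KHCO3, DMF, rt, argon
Reagents that add atoms: benzyl bromide, BrCc1ccccc1
Why: Site‑selective Williamson benzylation, relying on the 7‑hydroxyl (para to the pyranone carbonyl) being the most acidic phenol and the one ionised by hydrogencarbonate, as in the 7‑O‑alkylation of 5,6,7‑trihydroxyflavones, while the 6‑hydroxyl is less acidic and the 5‑hydroxyl is chelated.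

Step 11
Reactants: 18 7‑(benzyloxy)‑2‑[4,5‑bis(benzyloxy)‑2‑methoxyphenyl]‑5,6‑dihydroxy‑3,8‑dimethoxy‑4H‑chromen‑4‑one
Product: 19 7‑(benzyloxy)‑2‑[4,5‑bis(benzyloxy)‑2‑methoxyphenyl]‑5‑hydroxy‑3,6,8‑trimethoxy‑4H‑chromen‑4‑one
Conditions: MeI (1.5 equiv), K2CO3, acetone, 40 °C
Reagents that add atoms: iodomethane, CI
Why: Williamson methylation of the remaining unchelated 6‑hydroxyl, the chelated 5‑hydroxyl being inert to a small excess of iodomethane under these conditions.

Step 12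
Reactants: 19 7‑(benzyloxy)‑2‑[4,5‑bis(benzyloxy)‑2‑methoxyphenyl]‑5‑hydroxy‑3,6,8‑trimethoxy‑4H‑chromen‑4‑one
Product: 20 5,7,4',5'‑tetrahydroxy‑3,6,8,2'‑tetramethoxyflavone
Conditions: H2 (1 atm), Pd/C (10% Pd on carbon), EtOAc–MeOH, rt
Reagents that add atoms: none
Why: Catalytic hydrogenolysis of the three benzyl aryl ethers under conditions that should neither reduce the flavone C2–C3 double bond nor cleave methyl ethers.

**Compound list**

1 | 3,4‑bis(benzyloxy)benzaldehyde | O=Cc1ccc(OCc2ccccc2)c(OCc2ccccc2)c1 | starting material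
2 | 3,4‑bis(benzyloxy)phenyl formate (not isolated) | O=COc1ccc(OCc2ccccc2)c(OCc2ccccc2)c1 | intermediate
3 | 3,4‑bis(benzyloxy)phenol | Oc1ccc(OCc2ccccc2)c(OCc2ccccc2)c1 | intermediate
4 | 1,2‑bis(benzyloxy)‑4‑methoxybenzene | COc1ccc(OCc2ccccc2)c(OCc2ccccc2)c1 | intermediate
5 | methoxyacetic acid | COCC(=O)O | starting material
6 | 1‑[4,5‑bis(benzyloxy)‑2‑methoxyphenyl]‑2‑methoxyethan‑1‑one | COCC(=O)c1cc(OCc2ccccc2)c(OCc2ccccc2)cc1OC | intermediate
7 | 1‑[4,5‑bis(benzyloxy)‑2‑methoxyphenyl]‑2‑methoxybutane‑1,3‑dione (racemic) | COc1cc(OCc2ccccc2)c(OCc2ccccc2)cc1C(=O)C(OC)C(C)=O | intermediate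
8 | (E)‑1‑[4,5‑bis(benzyloxy)‑2‑methoxyphenyl]‑5‑(dimethylamino)‑2‑methoxypent‑4‑ene‑1,3‑dione (not isolated) | COc1cc(OCc2ccccc2)c(OCc2ccccc2)cc1C(=O)C(OC)C(=O)/C=C/N(C)C | intermediate
9 | 2‑[4,5‑bis(benzyloxy)‑2‑methoxyphenyl]‑5‑iodo‑3‑methoxy‑4H‑pyran‑4‑one | COc1cc(OCc2ccccc2)c(OCc2ccccc2)cc1-c1occ(I)c(=O)c1OC | intermediate
10 | 3,4‑di‑tert‑butoxycyclobut‑3‑ene‑1,2‑dione (di‑tert‑butyl squarate) | CC(C)(C)OC1=C(OC(C)(C)C)C(=O)C1=O | starting material
11 | {6‑[4,5‑bis(benzyloxy)‑2‑methoxyphenyl]‑5‑methoxy‑4‑oxo‑4H‑pyran‑3‑yl}magnesium chloride (not isolated) | COc1cc(OCc2ccccc2)c(OCc2ccccc2)cc1-c1occ([Mg]Cl)c(=O)c1OC | intermediate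
12 | 4‑{6‑[4,5‑bis(benzyloxy)‑2‑methoxyphenyl]‑5‑methoxy‑4‑oxo‑4H‑pyran‑3‑yl}‑2,3‑di‑tert‑butoxy‑4‑hydroxycyclobut‑2‑en‑1‑one (racemic) | COc1cc(OCc2ccccc2)c(OCc2ccccc2)cc1-c1occ(C2(O)C(OC(C)(C)C)=C(OC(C)(C)C)C2=O)c(=O)c1OC | intermediate
13 | (Z)‑4‑{6‑[4,5‑bis(benzyloxy)‑2‑methoxyphenyl]‑5‑methoxy‑4‑oxo‑4H‑pyran‑3‑yl}‑2,3‑di‑tert‑butoxy‑4‑hydroxybuta‑1,3‑dien‑1‑one (dienylketene, not isolated) | O=C=C(OC(C)(C)C)/C(OC(C)(C)C)=C(/O)c1coc(-c2cc(OCc3ccccc3)c(OCc3ccccc3)cc2OC)c(OC)c1=O | intermediate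
14 | 2‑[4,5‑bis(benzyloxy)‑2‑methoxyphenyl]‑6,7‑di‑tert‑butoxy‑5‑hydroxy‑3‑methoxy‑4H‑chromene‑4,8(8aH)‑dione (racemic, not isolated) | COc1cc(OCc2ccccc2)c(OCc2ccccc2)cc1C1=C(OC)C(=O)C2=C(O)C(OC(C)(C)C)=C(OC(C)(C)C)C(=O)C2O1 | intermediate
15 | 2‑[4,5‑bis(benzyloxy)‑2‑methoxyphenyl]‑6,7‑di‑tert‑butoxy‑5,8‑dihydroxy‑3‑methoxy‑4H‑chromen‑4‑one | COc1cc(OCc2ccccc2)c(OCc2ccccc2)cc1-c1oc2c(O)c(OC(C)(C)C)c(OC(C)(C)C)c(O)c2c(=O)c1OC | intermediate
16 | 2‑[4,5‑bis(benzyloxy)‑2‑methoxyphenyl]‑6,7‑di‑tert‑butoxy‑5‑hydroxy‑3,8‑dimethoxy‑4H‑chromen‑4‑one | COc1cc(OCc2ccccc2)c(OCc2ccccc2)cc1-c1oc2c(OC)c(OC(C)(C)C)c(OC(C)(C)C)c(O)c2c(=O)c1OC | intermediate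
17 | 2‑[4,5‑bis(benzyloxy)‑2‑methoxyphenyl]‑5,6,7‑trihydroxy‑3,8‑dimethoxy‑4H‑chromen‑4‑one | COc1cc(OCc2ccccc2)c(OCc2ccccc2)cc1-c1oc2c(OC)c(O)c(O)c(O)c2c(=O)c1OC | intermediate
18 | 7‑(benzyloxy)‑2‑[4,5‑bis(benzyloxy)‑2‑methoxyphenyl]‑5,6‑dihydroxy‑3,8‑dimethoxy‑4H‑chromen‑4‑one | COc1cc(OCc2ccccc2)c(OCc2ccccc2)cc1-c1oc2c(OC)c(OCc3ccccc3)c(O)c(O)c2c(=O)c1OC | intermediate
19 | 7‑(benzyloxy)‑2‑[4,5‑bis(benzyloxy)‑2‑methoxyphenyl]‑5‑hydroxy‑3,6,8‑trimethoxy‑4H‑chromen‑4‑one | COc1cc(OCc2ccccc2)c(OCc2ccccc2)cc1-c1oc2c(OC)c(OCc3ccccc3)c(OC)c(O)c2c(=O)c1OC | intermediate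
20 | 5,7,4',5'‑tetrahydroxy‑3,6,8,2'‑tetramethoxyflavone | COc1cc(O)c(O)cc1-c1oc2c(OC)c(O)c(OC)c(O)c2c(=O)c1OC | target

**Step count**

Total steps: 12. Longest linear sequence: 12 steps (1 → 20); compounds 5 and 10 enter as purchased reagents.

**Steps most likely to fail**

Step 6. The magnesiated pyranone may open by elimination of the ring oxygen anti to the C–Mg bond before it adds, because addition to the carbonyl flanked by a tert‑butoxy‑bearing carbon is slow. Fallback, setting out from 9: direct insertion of zinc (Zn dust, LiCl, THF, rt) should give the pyranonylzinc iodide F1, whose covalent C–Zn bond does not undergo this elimination. Its 1,2‑addition to 10 is then promoted by MgCl2 as Lewis acid at 0 °C, the way arylzinc halides are added to reactive carbonyl compounds. Quenching with NH4Cl returns the route at 12.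

Step 7. The free hydroxyl may add to the ketene (lactonisation to a 5H‑furanone after inward rotation), the ketene may be held reversibly by the C4 carbonyl oxygen, the tert‑butyl vinylogous ester may lose 2‑methylpropene before ring opening, and the hydroquinone may oxidise in air. Fallback, setting out from 12: the tertiary alcohol is silylated (Me3SiCl, Et3N, cat. DMAP, CH2Cl2) to the trimethylsilyl ether F2. Thermolysis of this 4‑silyloxycyclobutenone in toluene closes the same C8–C8a bond, cannot lactonise and should give the 5‑O‑silyl hydroquinone monoether F3. Brief treatment with aqueous citric acid in THF removes the silyl group and returns the route at 15.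

Step 10. Benzylation may spread over O6 and O7 or go twice, and the trihydroxy ring may be oxidised under base. Fallback, setting out from 16: the two tert‑butyl ethers are differentiated by chelation instead of by acidity. MgBr2·OEt2 in CH2Cl2 at 0 °C, bound between the 5‑oxygen and the C4 carbonyl, should cleave only the neighbouring 6‑O‑tert‑butyl ether; this is the mode by which alkoxy groups next to a chelated 5‑hydroxyl are removed selectively with AlCl3 or AlBr3. The product is the 7‑tert‑butoxy‑5,6‑diol F4. MeI with K2CO3 then methylates the unchelated 6‑hydroxyl to the 7‑tert‑butoxy‑3,6,8‑trimethoxy compound F5. CF3CO2H in CH2Cl2 frees the 7‑hydroxyl to give the dibenzyl ether F6, and hydrogenolysis over Pd/C returns the route at 20.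

Further compounds
F1 | step 6 | {6‑[4,5‑bis(benzyloxy)‑2‑methoxyphenyl]‑5‑methoxy‑4‑oxo‑4H‑pyran‑3‑yl}zinc iodide | COc1cc(OCc2ccccc2)c(OCc2ccccc2)cc1-c1occ([Zn]I)c(=O)c1OC
F2 | step 7 | 4‑{6‑[4,5‑bis(benzyloxy)‑2‑methoxyphenyl]‑5‑methoxy‑4‑oxo‑4H‑pyran‑3‑yl}‑2,3‑di‑tert‑butoxy‑4‑(trimethylsilyloxy)cyclobut‑2‑en‑1‑one (racemic) | COc1cc(OCc2ccccc2)c(OCc2ccccc2)cc1-c1occ(C2(O[Si](C)(C)C)C(OC(C)(C)C)=C(OC(C)(C)C)C2=O)c(=O)c1OC
F3 | step 7 | 2‑[4,5‑bis(benzyloxy)‑2‑methoxyphenyl]‑6,7‑di‑tert‑butoxy‑8‑hydroxy‑3‑methoxy‑5‑(trimethylsilyloxy)‑4H‑chromen‑4‑one | COc1cc(OCc2ccccc2)c(OCc2ccccc2)cc1-c1oc2c(O)c(OC(C)(C)C)c(OC(C)(C)C)c(O[Si](C)(C)C)c2c(=O)c1OC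
F4 | step 10 | 2‑[4,5‑bis(benzyloxy)‑2‑methoxyphenyl]‑7‑tert‑butoxy‑5,6‑dihydroxy‑3,8‑dimethoxy‑4H‑chromen‑4‑one | COc1cc(OCc2ccccc2)c(OCc2ccccc2)cc1-c1oc2c(OC)c(OC(C)(C)C)c(O)c(O)c2c(=O)c1OC
F5 | step 10 | 2‑[4,5‑bis(benzyloxy)‑2‑methoxyphenyl]‑7‑tert‑butoxy‑5‑hydroxy‑3,6,8‑trimethoxy‑4H‑chromen‑4‑one | COc1cc(OCc2ccccc2)c(OCc2ccccc2)cc1-c1oc2c(OC)c(OC(C)(C)C)c(OC)c(O)c2c(=O)c1OC
F6 | step 10 | 2‑[4,5‑bis(benzyloxy)‑2‑methoxyphenyl]‑5,7‑dihydroxy‑3,6,8‑trimethoxy‑4H‑chromen‑4‑one | COc1cc(OCc2ccccc2)c(OCc2ccccc2)cc1-c1oc2c(OC)c(O)c(OC)c(O)c2c(=O)c1OC
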